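**Strategy.** The plan reads the carbon chain that runs from the coumarin lactone carbon C2 through C3, C6′ and C5′ to C4′ as an opened 4-hydroxy-2-pyrone, and the dihydropyranone ring (O1′, C2′–C6′; primed locants) as a cyclodehydrated δ-hydroxy-β-diketone. In one operation a hexasubstituted salicylaldehyde condenses with an enantiopure 6-(2-hydroxypropyl)-4-hydroxy-2-pyrone. The phenol then opens the pyrone lactone, which closes the coumarin, and the diketone set free is closed by its own C2′ hydroxyl to the dihydropyranone, the last ring to form. The precursors are an aldehyde and a pyrone, neither containing the final ring. Both stereocentres come from the chiral pool: (S)-propylene oxide and (R)-β-butyrolactone.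

Key step: step 7

Remark: bromide 1 is taken as a purchasable building block, and aldehyde 9 is drawn in its open form, which equilibrates with its six-membered lactol; both forms enter step 7 through the same iminium ion.

Step 1
Reactants: 1 5-bromo-1,3-dimethoxy-2-methylbenzene
Product: 3 1-bromo-3,5-dimethoxy-2,4-dimethylbenzene, via aryllithium 2 (not isolated)
Conditions: LiN(i-Pr)2 (1.0 equiv), THF, −78 °C; then MeI, −78 → 0 °C
Reagents that add atoms: iodomethane, CI
Why: Directed ortho-metalation removes the ring C–H flanked by Br and OMe (the two such positions are equivalent) at −78 °C, where loss of LiBr to an aryne should be slow, and the aryllithium is alkylated by MeI.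

Step 2
Reactants: 3 1-bromo-3,5-dimethoxy-2,4-dimethylbenzene; 4 (S)-propylene oxide
Product: 6 (2S)-1-(3,5-dimethoxy-2,4-dimethylphenyl)propan-2-ol, via arylmagnesium bromide 5 (not isolated)
Conditions: Mg turnings, I2 (trace), THF, 50 °C; then CuI (10 mol %), 4, −30 → 0 °C; aqueous work-up
Reagents that add atoms: none
Why: Grignard formation followed by CuI-catalysed SN2 opening of the epoxide at its unsubstituted CH2 terminus leaves the stereocentre of 4 untouched and so should deliver the (S)-carbinol.

Step 3
Reactants: 6 (2S)-1-(3,5-dimethoxy-2,4-dimethylphenyl)propan-2-ol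
Product: 7 5-[(2S)-2-hydroxypropyl]-2,4-dimethylbenzene-1,3-diol
Conditions: BBr3 (4 equiv), CH2Cl2, −78 → 0 °C; then H2O
Reagents that add atoms: none
Why: Lewis-acid cleavage of both aryl methyl ethers by BBr3 (bromide attack on the O-methyl carbon), while the secondary alcohol is held as its borate at low temperature and should return unchanged on hydrolysis.

Step 4
Reactants: 7 5-[(2S)-2-hydroxypropyl]-2,4-dimethylbenzene-1,3-diol
Product: 9 2,4-dihydroxy-6-[(2S)-2-hydroxypropyl]-3,5-dimethylbenzaldehyde, via cyclic ethyl acetal 8 (not isolated)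
Conditions: HC(OEt)3 (3 equiv), TsOH·H2O (10 mol %), THF, rt; then 1 M aq. HCl, rt
Reagents that add atoms: triethyl orthoformate, CCOC(OCC)OCC; water, O
Why: Oxa-Pictet–Spengler-type formylation in which the side-chain alcohol exchanges into the orthoformate, the derived dialkoxycarbenium ion attacks the only free ring position (ortho and para to the two phenols) in a six-membered closure, and aqueous acid hydrolyses the cyclic acetal to the salicylaldehyde.

Step 5
Reactants: 10 2,2,6-trimethyl-4H-1,3-dioxin-4-one; 11 (R)-β-butyrolactone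
Product: 13 6-[(4R)-4-hydroxy-2-oxopentyl]-2,2-dimethyl-4H-1,3-dioxin-4-one, via lithium dienolate 12 (not isolated)
Conditions: 10 (1.5 equiv), LiN(i-Pr)2 (1.5 equiv), THF, −78 °C; then 11 (1.0 equiv), −78 → −40 °C; AcOH quench
Reagents that add atoms: none
Why: Claisen-type acylation in which the γ-carbon of the dioxinone dienolate attacks the strained lactone carbonyl, acyl–oxygen cleavage releases the ring strain and the alkoxide formed deprotonates the new β-diketone, so the stereocentre of 11 is carried over unchanged.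

Step 6
Reactants: 13 6-[(4R)-4-hydroxy-2-oxopentyl]-2,2-dimethyl-4H-1,3-dioxin-4-one
Product: 15 4-hydroxy-6-[(2R)-2-hydroxypropyl]-2H-pyran-2-one, via acylketene 14 (not isolated)
Conditions: PhMe (high dilution), 110 °C
Reagents that add atoms: none
Why: Thermal retro-[4+2] loss of acetone from the dioxinone gives an acylketene that is trapped in a six-membered closure by the enol oxygen of the 5-keto group, the standard dioxinone route to 6-substituted 4-hydroxy-2-pyrones.

Step 7
Reactants: 9 2,4-dihydroxy-6-[(2S)-2-hydroxypropyl]-3,5-dimethylbenzaldehyde; 15 4-hydroxy-6-[(2R)-2-hydroxypropyl]-2H-pyran-2-one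
Product: 18 7-hydroxy-5-[(2S)-2-hydroxypropyl]-6,8-dimethyl-3-[(2R)-2-methyl-4-oxo-3,4-dihydro-2H-pyran-6-yl]-2H-chromen-2-one, via arylidene-pyrandione 16 (not isolated), via coumarinyl diketone 17 (not isolated)
Conditions: piperidine (0.2 equiv), AcOH (0.2 equiv), EtOH, 60 °C; then TsOH·H2O (0.5 equiv), 60 °C
Reagents that add atoms: none
Why: Amine-catalysed Knoevenagel condensation joins the aldehyde carbon of 9 to the nucleophilic C3 of pyrone 15 to give 16, the ortho phenol then attacks the pyrone lactone carbonyl and expels the enol oxygen (translactonization), which closes the coumarin and unmasks β-diketone 17, and after acidification the C2′ hydroxyl adds to the coumarin-bound ketone and water is lost to give the dihydropyranone. The closest known reactions are the condensation of salicylaldehydes with 4-hydroxy-6-methyl-2-pyrone to 3-acetoacetylcoumarins and the acid cyclodehydration of δ-hydroxy-β-diketones to 2,3-dihydro-4H-pyran-4-ones. The coumarin ring closes by 6-exo-trig acyl substitution (lactonization), and the dihydropyranone ring closes by 6-exo-trig hemiketalization followed by dehydration to the C5′=C6′ enol ether. No new stereocentre is formed: C2′ comes from 11 and its C–O bond is never broken, and the side-chain carbinol comes from 4. The phenol must attack the lactone carbonyl and not the C4 ketone of 16, which is secured because ketone addition is reversible whereas lactone exchange gives the aromatic coumarin irreversibly. Only the C2′ hydroxyl can reach the C6′ carbonyl through a six-membered ring (the aryl side-chain hydroxyl would need an eight-membered one), and acidic closure avoids base-mediated retro-oxa-Michael racemization at C2′.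

**Compound list**

1 | 5-bromo-1,3-dimethoxy-2-methylbenzene | COc1cc(Br)cc(OC)c1C | starting material
2 | (6-bromo-2,4-dimethoxy-3-methylphenyl)lithium | COc1cc(Br)c([Li])c(OC)c1C | intermediate
3 | 1-bromo-3,5-dimethoxy-2,4-dimethylbenzene | COc1cc(Br)c(C)c(OC)c1C | intermediate
4 | (S)-propylene oxide, (2S)-2-methyloxirane | C[C@H]1CO1 | starting material
5 | (3,5-dimethoxy-2,4-dimethylphenyl)magnesium bromide | COc1cc([Mg]Br)c(C)c(OC)c1C | intermediate
6 | (2S)-1-(3,5-dimethoxy-2,4-dimethylphenyl)propan-2-ol | COc1cc(C[C@H](C)O)c(C)c(OC)c1C | intermediate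
7 | 5-[(2S)-2-hydroxypropyl]-2,4-dimethylbenzene-1,3-diol | Cc1c(O)cc(C[C@H](C)O)c(C)c1O | intermediate
8 | (3S)-1-ethoxy-3,5,7-trimethyl-3,4-dihydro-1H-isochromene-6,8-diol (both C1 epimers) | CCOC1O[C@@H](C)Cc2c(C)c(O)c(C)c(O)c21 | intermediate
9 | 2,4-dihydroxy-6-[(2S)-2-hydroxypropyl]-3,5-dimethylbenzaldehyde | O=Cc1c(O)c(C)c(O)c(C)c1C[C@H](C)O | intermediate
10 | 2,2,6-trimethyl-4H-1,3-dioxin-4-one | CC1=CC(=O)OC(C)(C)O1 | starting material
11 | (R)-β-butyrolactone, (4R)-4-methyloxetan-2-one | C[C@@H]1CC(=O)O1 | starting material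
12 | lithium 2,2-dimethyl-6-methylidene-6H-1,3-dioxin-4-olate (dienolate of 10) | C=C1C=C(O[Li])OC(C)(C)O1 | intermediate
13 | 6-[(4R)-4-hydroxy-2-oxopentyl]-2,2-dimethyl-4H-1,3-dioxin-4-one | C[C@@H](O)CC(=O)CC1=CC(=O)OC(C)(C)O1 | intermediate
14 | (7R)-7-hydroxyoct-1-ene-1,3,5-trione (acylketene) | C[C@@H](O)CC(=O)CC(=O)C=C=O | intermediate
15 | 4-hydroxy-6-[(2R)-2-hydroxypropyl]-2H-pyran-2-one | C[C@@H](O)CC1=CC(O)=CC(=O)O1 | intermediate
16 | 3-{2,4-dihydroxy-6-[(2S)-2-hydroxypropyl]-3,5-dimethylbenzylidene}-6-[(2R)-2-hydroxypropyl]-2H-pyran-2,4(3H)-dione | C[C@@H](O)CC1=CC(=O)C(=Cc2c(O)c(C)c(O)c(C)c2C[C@H](C)O)C(=O)O1 | intermediate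
17 | 7-hydroxy-3-[(5R)-5-hydroxy-3-oxohexanoyl]-5-[(2S)-2-hydroxypropyl]-6,8-dimethyl-2H-chromen-2-one | C[C@@H](O)CC(=O)CC(=O)c1cc2c(C[C@H](C)O)c(C)c(O)c(C)c2oc1=O | intermediate
18 | 7-hydroxy-5-[(2S)-2-hydroxypropyl]-6,8-dimethyl-3-[(2R)-2-methyl-4-oxo-3,4-dihydro-2H-pyran-6-yl]-2H-chromen-2-one | Cc1c(O)c(C)c2oc(=O)c(C3=CC(=O)C[C@@H](C)O3)cc2c1C[C@H](C)O | target

**Step count.** Total: 7 steps. Longest linear sequence: 5 steps (steps 1–4, then step 7); the pyrone arm is steps 5–6.

**Steps most likely to fail**

Step 7. The arylidene intermediate may be diverted, either by addition of a second pyrone or by addition of the aryl side-chain hydroxyl to the benzylidene carbon without reversion. The β-hydroxy ketone may also suffer retro-aldol cleavage or elimination before ring closure, which would erode C2′. The fallback sets out from 9 and builds the coumarin first with a simpler partner. Knoevenagel condensation with ethyl acetoacetate (piperidine cat., EtOH) should give 3-acetyl-7-hydroxy-5-[(2S)-2-hydroxypropyl]-6,8-dimethyl-2H-chromen-2-one F1. Silylation of both hydroxyls (TBSCl, imidazole, DMF) should give 3-acetyl-7-[(tert-butyldimethylsilyl)oxy]-5-{(2S)-2-[(tert-butyldimethylsilyl)oxy]propyl}-6,8-dimethyl-2H-chromen-2-one F2. Kinetic enolization (LiN(SiMe3)2, THF, −78 °C) and Claisen-type acylation with lactone 11 should give 7-[(tert-butyldimethylsilyl)oxy]-5-{(2S)-2-[(tert-butyldimethylsilyl)oxy]propyl}-3-[(5R)-5-hydroxy-3-oxohexanoyl]-6,8-dimethyl-2H-chromen-2-one F3. Aqueous HF in MeCN should then remove both silyl groups and close the dihydropyranone, coming back to the route at 18.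

Step 5. The dienolate may act as a base toward the lactone (α-deprotonation and β-elimination to crotonate), or open it by alkyl–oxygen instead of acyl–oxygen cleavage. The fallback sets out from 11 and 10 and replaces the lactone by a protected Weinreb amide. Aminolysis of 11 (MeNH(OMe)·HCl, AlMe3, CH2Cl2) should give (3R)-3-hydroxy-N-methoxy-N-methylbutanamide F4. Silylation (TBSCl, imidazole) should give (3R)-3-[(tert-butyldimethylsilyl)oxy]-N-methoxy-N-methylbutanamide F5. Acylation of dienolate 12 (from 10, LiN(i-Pr)2, THF, −78 °C) with F5 should give 6-{(4R)-4-[(tert-butyldimethylsilyl)oxy]-2-oxopentyl}-2,2-dimethyl-4H-1,3-dioxin-4-one F6. Desilylation with HF·pyridine in THF comes back to the route at 13.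

Step 4. Orthoester formation at the phenolic oxygens may outpace ring closure, or the electron-rich cyclic acetal may ionize to a quinone methide and oligomerize. The fallback sets out from 6 and installs the formyl group through a halogen–metal exchange before the phenols are freed. Bromination at the single free ring position (NBS, MeCN, 0 °C) should give (2S)-1-(2-bromo-3,5-dimethoxy-4,6-dimethylphenyl)propan-2-ol F7. Bromine–lithium exchange on the alkoxide (n-BuLi, 2.2 equiv, THF, −78 °C) and quench with DMF should give 2-[(2S)-2-hydroxypropyl]-4,6-dimethoxy-3,5-dimethylbenzaldehyde F8. Demethylation with BBr3 (CH2Cl2, −78 → 0 °C) comes back to the route at 9.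

**Further compounds**

F1 | step 7 | 3-acetyl-7-hydroxy-5-[(2S)-2-hydroxypropyl]-6,8-dimethyl-2H-chromen-2-one | CC(=O)c1cc2c(C[C@H](C)O)c(C)c(O)c(C)c2oc1=O
F2 | step 7 | 3-acetyl-7-[(tert-butyldimethylsilyl)oxy]-5-{(2S)-2-[(tert-butyldimethylsilyl)oxy]propyl}-6,8-dimethyl-2H-chromen-2-one | CC(=O)c1cc2c(C[C@H](C)O[Si](C)(C)C(C)(C)C)c(C)c(O[Si](C)(C)C(C)(C)C)c(C)c2oc1=O
F3 | step 7 | 7-[(tert-butyldimethylsilyl)oxy]-5-{(2S)-2-[(tert-butyldimethylsilyl)oxy]propyl}-3-[(5R)-5-hydroxy-3-oxohexanoyl]-6,8-dimethyl-2H-chromen-2-one | C[C@@H](O)CC(=O)CC(=O)c1cc2c(C[C@H](C)O[Si](C)(C)C(C)(C)C)c(C)c(O[Si](C)(C)C(C)(C)C)c(C)c2oc1=O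
F4 | step 5 | (3R)-3-hydroxy-N-methoxy-N-methylbutanamide | C[C@@H](O)CC(=O)N(C)OC
F5 | step 5 | (3R)-3-[(tert-butyldimethylsilyl)oxy]-N-methoxy-N-methylbutanamide | C[C@@H](O[Si](C)(C)C(C)(C)C)CC(=O)N(C)OC
F6 | step 5 | 6-{(4R)-4-[(tert-butyldimethylsilyl)oxy]-2-oxopentyl}-2,2-dimethyl-4H-1,3-dioxin-4-one | C[C@@H](O[Si](C)(C)C(C)(C)C)CC(=O)CC1=CC(=O)OC(C)(C)O1
F7 | step 4 | (2S)-1-(2-bromo-3,5-dimethoxy-4,6-dimethylphenyl)propan-2-ol | COc1c(C)c(OC)c(Br)c(C[C@H](C)O)c1C
F8 | step 4 | 2-[(2S)-2-hydroxypropyl]-4,6-dimethoxy-3,5-dimethylbenzaldehyde | COc1c(C)c(OC)c(C=O)c(C[C@H](C)O)c1C
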